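At late times a flask holds what the coupling partner bought before it went, so I start from how that reagent is shared.

the same everywhere: substrate 0.50 mM; coupling partner 0.600 mM; impurity 6.9 µM; time 20 s
- grey: free catalyst 12 µM
- teal: free catalyst 18 µM
- blue: free catalyst 27 µM

    substrate + free catalyst ⇌ free catalyst + intermediate (K1 = 1.7, k1 = 1.2 × 10⁵ L mol⁻¹ s⁻¹)
    coupling partner + free catalyst + intermediate → free catalyst + product (k2 = 2.0 × 10⁷ L² mol⁻² s⁻¹)
    substrate + free catalyst → spent catalyst B (k3 = 84 L mol⁻¹ s⁻¹)
    free catalyst + impurity → spent catalyst A (k4 = 1.3 × 10⁵ L mol⁻¹ s⁻¹)
    coupling partner → decomposed reagent (k5 = 0.045 s⁻¹)

* which of these there is most of at the end, counted by the substrate in it, grey (intermediate / substrate / product)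
* which of these there is most of at the end, counted by the substrate in it, teal (intermediate / substrate / product)
* which of these there is most of at the end, counted by the substrate in it, blue (intermediate / substrate / product)
* the largest of these amounts at the end, in percent of the substrate charged, grey
* the largest of these amounts at the end, in percent of the substrate charged, teal
* the largest of these amounts at the end, in percent of the substrate charged, blue

The impurity's constant 1.3 × 10⁵ L mol⁻¹ s⁻¹ is far above the 84 L mol⁻¹ s⁻¹ of the substrate's loss to spent catalyst B, and even in grey the impurity lasts about 1.51 s, shorter than 20 s. So I subtract it at once and keep a working catalyst of 5.10 µM, 0.0111 mM and 0.0201 mM in grey, teal and blue. Binding takes about 1.63 s in grey, also shorter than 20 s, so I treat it as a pre-equilibrium: 63.0% of the pool, substrate plus intermediate, sits as intermediate. Catalyst loss to substrate starts at 0.0420 s⁻¹ with the full charge of substrate and is 0.0156 s⁻¹ when the whole pool is still there and bound to its share, both slower than one per run, so I leave it out and my product figures lean high.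

Coupling and decay both carry [coupling partner], which cancels in their ratio, leaving pool over a fixed concentration. That concentration is the break-even pool g, the decay constant divided by coupling constant, working catalyst and intermediate share, which in teal is 0.322 mM. In grey it is 0.701 mM, in blue 0.178 mM.

My first way, for teal, goes by the clock: let the coupling partner fade by decay alone, and product reaches 66.9%. My second way is a ledger: each unit of pool lost costs g/pool of decay, so decay has cost g times the logarithm of charged pool over present pool. A pool of 0.200 mM then needs 0.595 mM of coupling partner, about the 0.600 mM charged, so teal's ceiling is 60.0% product. The clock overdraws: it spends 0.691 mM, more than the charge.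

I repair it by letting the coupling partner also pay for coupling at a mean pool of 0.350 mM, which gives teal a fading rate of 0.0939 s⁻¹. Then teal gives product 53.1% and intermediate 29.5%. Grey gives product 34.5% and intermediate 41.3%. Blue gives product 65.3% and intermediate 21.9%.

The forecast gives intermediate at 43% in grey, product at 49% in teal and product at 64% in blue, holding that “only the grey run stalls with intermediate ahead of product”.

The flasks end with intermediate at 43.5% in grey, product at 48.7% in teal and product at 64.1% in blue. In blue, coupling uses coupling partner 2.1 times as fast as decay at 0.243 s, but 0.83 times as fast at 20.0 s. The blue pool then stands at 0.177 mM, level with g. With 2.0 mM of substrate and blue's g, the ledger puts decay at 0.0559 mM, and that neighbour flask holds 0.0706 mM of decomposed reagent at 20.0 s.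

(The rate constants stand for no real mixture; the rest is arithmetic.)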